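(The runs were generated by integration from invented constants, and the scatter is random.)

If a product molecule can lose its hand after it is made, then follow one molecule through two forks: at birth it turns left or right, and as it ages it may change sides. Read both chances from the two earlier runs, winter and dusk, and carry them to the new flask.

| setting | winter | dusk | flask |
|---|---|---|---|
| left-handed substrate | 1.4 M | 1.4 M | 1.4 M |
| right-handed substrate | 1.4 M | 1.4 M | 1.4 M |
| gas | 170 mM (held) | 170 mM (held) | 170 mM (held) |
| free catalyst | 14 mol% | 22 mol% | 10 mol% |
| remark | run made earlier | run made earlier |  |
| time |  |  | 10 h |

| run | time / h | left-handed product / % | right-handed product / % | left-handed substrate / % |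
|---|---|---|---|---|
| winter | 1.00 | 0.6 | 0.3 | 49.8 |
| winter | 3.00 | 2.1 | 1.1 | 48.5 |
| winter | 6.00 | 4.6 | 3.1 | 45.2 |
| winter | 8.00 | 5.8 | 3.9 | 43.5 |
| winter | 12.0 | 9.2 | 6.1 | 40.6 |
| dusk | 2.50 | 1.9 | 1.4 | 48.1 |
| dusk | 5.00 | 4.2 | 2.3 | 46.0 |
| dusk | 8.00 | 7.0 | 4.5 | 43.0 |
| dusk | 10.0 | 8.9 | 6.1 | 40.4 |
| dusk | 12.0 | 10.1 | 7.0 | 39.2 |

(readings scatter by 0.3 percentage points)

- free catalyst is single-handed; left-handed substrate and right-handed substrate are mirror images of each other, charged as a racemate, each of them at the stated concentration
- the earlier runs were read with a standard deviation of 0.3 percentage points
- at the start none of the gas is in solution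
- an excess is the difference of the two amounts in percent of their sum
- an excess is below zero if the other one leads

* excess of left-handed product over right-handed product in the product at 1.0 h
* excess of left-handed product over right-handed product in the product at 10 h
* part of the left-handed substrate and right-handed substrate charged together that has reacted at 10 h

Pool the four readings up to 5.00 h in the two runs. Their products sum to 13.9% of the charge and give an excess of 26.6%, while the five readings from 8.00 h on give 19.5%. Take the mean age of the product as half the elapsed time, since the winter run holds half of its last product at half of its last time; the early pool is then 1.44 h old and the late pool 5.00 h. Divide the logarithm of the ratio of the two excesses by the difference of the ages to get the fade rate, 0.0869 h⁻¹, the fraction of the excess lost per hour of mean age. Run it back to age zero for a birth excess of 30.2%, a selectivity factor of 1.87, then forward: my excess is 28.9% at 1.0 h and 19.5% at 10 h.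

The weak link is the early pool, whose excess wobbles by 6.10%. Push it that far each way and reckon again: the excess at 1.0 h swings from 20.8% to 37.5%, while at 10 h it stays put, that age being the late pool's own.

The forecast gives 22% (14% to 33%) and 20% (16.5% to 23.5%), with 11.2% reacted (9.8% to 12.6%), holding that the early values “only hint at something higher”. My early excess stands higher than its figure; for the part reacted, on which the fade rate is silent, take the forecast's number.

The flask gives 34.2% at 1.0 h and 21.9% at 10 h, with 10.8% reacted, and it runs by these steps:

    2 free catalyst → spent catalyst (k = 0.0871 L mol⁻¹ h⁻¹)
    left-handed substrate ⇌ right-handed substrate (k = 0.0363 h⁻¹)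
    reagent + free catalyst + right-handed substrate → free catalyst + right-handed product (k = 0.789 L² mol⁻² h⁻¹)
    reagent + free catalyst + left-handed substrate → free catalyst + left-handed product (k = 1.66 L² mol⁻² h⁻¹)
    gas ⇌ reagent, rate k5*(csat - [reagent]) (kL = 0.422 h⁻¹)
    left-handed product ⇌ right-handed product (k = 0.0513 h⁻¹)

Left-handed product and right-handed product pass into each other with the constant 0.0513 h⁻¹. Multiply the early excess of this flask by the fade over the 4.50 h between the two mean ages and you get 23.1% for the later time, 1.3 percentage points above what the flask shows. Do the same for the neighbouring flask with 4 mol% of free catalyst, which has 34.3% at the same early time: the step gives 23.2%, and that flask stands at 22.8%.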